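**Retrosynthetic overview**
- The target aldehyde comes from its C3 dimethyl acetal by acid hydrolysis. The acetal comes from an o-alkynylaryl orthoformate by a Pt(II)-catalysed 5-endo ring closure that forms the furan O–C2 bond, with 1,3 O→C shift of the CH(OMe)2 group onto C3.
- The orthoformate comes from the diarylalkyne triol and trimethyl orthoformate; all three OH groups are capped transiently.
- The diarylalkyne comes from Sonogashira coupling of an o-iodophenol with an arylacetylene.
- The iodophenol comes from dihydroconiferyl alcohol and that from eugenol; the arylacetylene comes from vanillin.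
- Ring order: both benzene rings are bought; the furan ring is the only ring made and it is closed last.

Assumption: the target has no stereocentre and no stereogenic double bond, so it is achiral and needs no stereocontrol.

**Step 1**
Reactants: 1 eugenol (4-allyl-2-methoxyphenol)
Product: 3 dihydroconiferyl alcohol 4-(3-hydroxypropyl)-2-methoxyphenol, via bis(9-BBN) adduct 2 (not isolated)
Conditions: 9-BBN (2.2 equiv), THF, 0 °C → rt; then 3 M NaOH, 30% H2O2, 0 °C → rt
Reagents that add atoms: 9-BBN, [H]B1C2CCCC1CCC2 (its atoms stay only in 2); hydrogen peroxide, OO (oxygen of the new OH)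
Why: Brown hydroboration–oxidation; 9-BBN adds to the terminal alkene with >99:1 anti-Markovnikov selectivity (one further equivalent is consumed by the phenol O–H), and alkaline peroxide converts C–B into C–OH and frees the phenol.

**Step 2**
Reactants: 3 dihydroconiferyl alcohol
Product: 4 4-(3-hydroxypropyl)-2-iodo-6-methoxyphenol
Conditions: I2 (1.05 equiv), NaHCO3, THF–H2O, 0 °C → rt
Reagents that add atoms: iodine, II
Why: Electrophilic aromatic iodination directed by the phenol(ate); the para position is blocked and only one position ortho to OH is free, so mono-iodination occurs there.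

**Step 3**
Reactants: 5 vanillin (4-hydroxy-3-methoxybenzaldehyde)
Product: 6 4-ethynyl-2-methoxyphenol
Conditions: Ohira–Bestmann reagent (1.5 equiv), K2CO3 (3 equiv), MeOH, rt
Reagents that add atoms: dimethyl (1-diazo-2-oxopropyl)phosphonate, COP(=O)(OC)C(=[N+]=[N-])C(C)=O (supplies the terminal alkyne carbon)
Why: Seyferth–Gilbert homologation in the Ohira–Bestmann variant; methanolysis releases the diazomethylphosphonate anion, which olefinates the aldehyde and loses N2 with a 1,2-H shift to give the alkyne, and excess base tolerates the free phenol.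

**Step 4**
Reactants: 4 4-(3-hydroxypropyl)-2-iodo-6-methoxyphenol; 6 4-ethynyl-2-methoxyphenol
Product: 7 4-(3-hydroxypropyl)-2-[(4-hydroxy-3-methoxyphenyl)ethynyl]-6-methoxyphenol
Conditions: Pd(PPh3)2Cl2 (3 mol%), CuI (5 mol%), Et3N, THF (degassed), rt
Reagents that add atoms: none
Why: Sonogashira coupling of an aryl iodide with a terminal alkyne tolerates free OH groups, and running it at room temperature keeps the o-alkynylphenol from cyclising early.

**Step 5**
Reactants: 7 4-(3-hydroxypropyl)-2-[(4-hydroxy-3-methoxyphenyl)ethynyl]-6-methoxyphenol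
Product: 10 2-(4-hydroxy-3-methoxyphenyl)-5-(3-hydroxypropyl)-7-methoxy-1-benzofuran-3-carbaldehyde, via tris(dimethoxymethyl) ether 8 (not isolated), via C3 dimethyl acetal 9 (not isolated)
Conditions: HC(OMe)3 (neat), CSA (1 mol%), 40 °C, MeOH stripped in vacuo; then PtCl2 (5 mol%), 1,5-COD (20 mol%), PhMe, 40 °C; then 1 M HCl, THF–MeOH, rt
Reagents that add atoms: trimethyl orthoformate, COC(OC)OC (supplies the formyl carbon); water, O (supplies the aldehyde oxygen)
Why: Proposed new method: acid-catalysed orthoester exchange caps all three OH groups as O–CH(OMe)2, then Pt(II) π-activates the alkyne, the aryl orthoformate oxygen attacks anti in a 5-endo-dig mode to form the O–C2 bond, the oxonium releases a resonance-stabilised dimethoxycarbenium ion that is recaptured at C3 by the benzofuran-3-yl–platinum species (net 1,3 O→C shift of a masked formyl group), and aqueous acid finally unmasks CHO and removes the two spectator orthoformates; the closest known reaction type is the Pt(II)-catalysed carboalkoxylation of o-alkynylphenyl acetals and allyl ethers (1,3-shift of α-alkoxyalkyl or allyl groups) to 2,3-disubstituted benzofurans, which to my knowledge has not been run with an orthoformate-derived dialkoxymethyl migrating group.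

**Compound list**
1 | eugenol (4-allyl-2-methoxyphenol) | C=CCc1ccc(O)c(OC)c1 | starting material
2 | 9-{3-[4-(9-borabicyclo[3.3.1]nonan-9-yloxy)-3-methoxyphenyl]propyl}-9-borabicyclo[3.3.1]nonane (bis(9-BBN) adduct: alkyl–B at the chain end, O–B at the phenol) | COc1cc(CCCB2C3CCCC2CCC3)ccc1OB1C2CCCC1CCC2 | intermediate
3 | dihydroconiferyl alcohol, 4-(3-hydroxypropyl)-2-methoxyphenol | OCCCc1ccc(O)c(OC)c1 | intermediate
4 | 4-(3-hydroxypropyl)-2-iodo-6-methoxyphenol | OCCCc1cc(I)c(O)c(OC)c1 | intermediate
5 | vanillin (4-hydroxy-3-methoxybenzaldehyde) | COc1cc(C=O)ccc1O | starting material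
6 | 4-ethynyl-2-methoxyphenol | COc1cc(C#C)ccc1O | intermediate
7 | 4-(3-hydroxypropyl)-2-[(4-hydroxy-3-methoxyphenyl)ethynyl]-6-methoxyphenol | OCCCc1cc(OC)c(O)c(C#Cc2ccc(O)c(OC)c2)c1 | intermediate
8 | 1-(dimethoxymethoxy)-2-{[4-(dimethoxymethoxy)-3-methoxyphenyl]ethynyl}-4-[3-(dimethoxymethoxy)propyl]-6-methoxybenzene (tris-orthoformate of 7) | COC(OC)OCCCc1cc(OC)c(OC(OC)OC)c(C#Cc2ccc(OC(OC)OC)c(OC)c2)c1 | intermediate
9 | 3-(dimethoxymethyl)-2-[4-(dimethoxymethoxy)-3-methoxyphenyl]-5-[3-(dimethoxymethoxy)propyl]-7-methoxy-1-benzofuran | COC(OC)OCCCc1cc(OC)c2oc(-c3ccc(OC(OC)OC)c(OC)c3)c(C(OC)OC)c2c1 | intermediate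
10 | 2-(4-hydroxy-3-methoxyphenyl)-5-(3-hydroxypropyl)-7-methoxy-1-benzofuran-3-carbaldehyde (achiral) | COc1cc(-c2oc3c(OC)cc(CCCO)cc3c2C=O)ccc1O | target

**Step count**
Total: 5 steps (4 if compound 3, which is itself sold, is bought instead of made from eugenol). Longest linear sequence: 4 steps (steps 1, 2, 4, 5; compounds 1 → 3 → 4 → 7 → 10).

**Steps most likely to fail**

Step 5 (the proposed new step). The hindered phenol may exchange incompletely with the orthoformate, in which case it simply cyclises to the 3-unsubstituted benzofuran. The dimethoxycarbenium ion may also escape before it is recaptured at C3. The fallback is known chemistry and sets out from 7. Pd(II)-catalysed methoxycarbonylative cyclisation (PdCl2 cat., CuCl2, NaOAc, CO 1 atm, MeOH, rt) closes the same O–C2 bond and gives methyl 2-(4-hydroxy-3-methoxyphenyl)-5-(3-hydroxypropyl)-7-methoxy-1-benzofuran-3-carboxylate F1. LiAlH4 in THF at 0 °C reduces the ester to 4-[3-(hydroxymethyl)-5-(3-hydroxypropyl)-7-methoxy-1-benzofuran-2-yl]-2-methoxyphenol F2. MnO2 in CH2Cl2 then oxidises the benzofuran-3-ylmethanol selectively over the saturated primary alcohol, and the route is rejoined at 10.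

Step 4. The electron-rich free iodophenol may couple slowly, the alkyne may homocouple, or the product may cyclise under Pd/Cu to the 3-unsubstituted benzofuran, which the key step cannot use. The fallback sets out from 4. Acetylation (Ac2O, pyridine) gives 3-(4-acetoxy-3-iodo-5-methoxyphenyl)propyl acetate F3, in which the ring is less electron-rich and the phenol cannot cyclise. Sonogashira coupling with 6 (Pd(PPh3)2Cl2, CuI, Et3N, 50 °C) gives 3-{4-acetoxy-3-[(4-hydroxy-3-methoxyphenyl)ethynyl]-5-methoxyphenyl}propyl acetate F4. Methanolysis (K2CO3, MeOH, 0 °C) removes both acetates and the route is rejoined at 7.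

Step 3. Under the basic conditions vanillin is a phenoxide (a vinylogous carboxylate), so the aldehyde may react sluggishly with the diazophosphonate anion. The fallback puts the alkyne on the other ring and sets out from 4. Sonogashira coupling with trimethylsilylacetylene (C[Si](C)(C)C#C) gives 4-(3-hydroxypropyl)-2-methoxy-6-[(trimethylsilyl)ethynyl]phenol F5. A one-pot CsF-promoted desilylative Sonogashira coupling with bought 4-iodo-2-methoxyphenol (COc1cc(I)ccc1O) then rejoins the route at 7, and compounds 5 and 6 are no longer needed.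

**Further compounds**
F1 | step 5 | methyl 2-(4-hydroxy-3-methoxyphenyl)-5-(3-hydroxypropyl)-7-methoxy-1-benzofuran-3-carboxylate | COC(=O)c1c(-c2ccc(O)c(OC)c2)oc2c(OC)cc(CCCO)cc12
F2 | step 5 | 4-[3-(hydroxymethyl)-5-(3-hydroxypropyl)-7-methoxy-1-benzofuran-2-yl]-2-methoxyphenol | OCc1c(-c2ccc(O)c(OC)c2)oc2c(OC)cc(CCCO)cc12
F3 | step 4 | 3-(4-acetoxy-3-iodo-5-methoxyphenyl)propyl acetate | CC(=O)OCCCc1cc(I)c(OC(C)=O)c(OC)c1
F4 | step 4 | 3-{4-acetoxy-3-[(4-hydroxy-3-methoxyphenyl)ethynyl]-5-methoxyphenyl}propyl acetate | CC(=O)OCCCc1cc(OC)c(OC(C)=O)c(C#Cc2ccc(O)c(OC)c2)c1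
F5 | step 3 | 4-(3-hydroxypropyl)-2-methoxy-6-[(trimethylsilyl)ethynyl]phenol | C[Si](C)(C)C#Cc1cc(CCCO)cc(OC)c1O
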